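**Retrosynthetic overview**
1. Target ⇐ Evans–Tishchenko reduction of a C8-hydroxy-C10-ketone with isobutyraldehyde; this places the last isobutyrate on O8 only and sets C10.
2. Key disconnection C1–C7: nickel-catalysed radical cross-electrophile coupling of a fully acylated 1,2-epoxycyclohexane with a 2-bromoallylic alcohol; the C1 radical comes from the in-situ iodohydrin and the oxirane oxygen becomes the free C2 hydroxyl.
3. Epoxide ⇐ toluene cis-dihydrodiol by hydroxyl-directed epoxidation at C3/C4, diacylation, anti hydrolysis at C3, a second hydroxyl-directed epoxidation at C1/C2, and acylation.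
4. Bromide ⇐ diisopinocampheylboron aldol of 2-bromoacrolein with 3-hydroxy-3-methylbutan-2-one.
5. Ring order: the carbocycle is the dearomatised toluene ring (step 1) and is never closed by cyclisation; oxirane one (C3–C4) is made in step 2 and opened in step 4, oxirane two (C1–C2) is made in step 5 and opened in step 8.

Assumption and convention: 2-bromoacrolein and the toluene-dioxygenase strain are bought. Ring locants C1–C6 follow the target (C1 carries the side chain, C4 the methyl); the side chain is C7 (attached to C1, carries =CH2), C8, C9, C10, C11. β is the ring face of the C4 hydroxyl, α the opposite face.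

**Step 1**
Reactants: 1 toluene
Product: 2 (1S,2R)-3-methylcyclohexa-3,5-diene-1,2-diol
Conditions: E. coli JM109(pDTG601) whole cells (toluene dioxygenase), glucose, air, phosphate buffer pH 7.2, 35 °C
Reagents that add atoms: dioxygen O=O
Why: Enzymatic arene cis-dihydroxylation (toluene dioxygenase) adds both oxygen atoms of O2 to one face of the C5–C6 bond with >98% ee, which sets C5 and C6.

**Step 2**
Reactants: 2 (1S,2R)-3-methylcyclohexa-3,5-diene-1,2-diol
Product: 3 (1S,2S,3S,6R)-1-methyl-7-oxabicyclo[4.1.0]hept-4-ene-2,3-diol (3β,4β-epoxide with 5β,6β-diol)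
Conditions: t-BuOOH (1.05 equiv), VO(acac)2 (2 mol%), CH2Cl2, 0 °C
Reagents that add atoms: tert-butyl hydroperoxide CC(C)(C)OO
Why: Hydroxyl-directed vanadium-catalysed epoxidation (Sharpless–Michaelson) oxidises the more electron-rich trisubstituted C3=C4 bond, allylic to the C5 hydroxyl, on the face of that hydroxyl, which sets the β C4–O bond and a β oxirane at C3 that is inverted in step 4.

**Step 3**
Reactants: 3 (1S,2S,3S,6R)-1-methyl-7-oxabicyclo[4.1.0]hept-4-ene-2,3-diol
Product: 5 5β-acetoxy-3β,4β-epoxy-6β-isobutyryloxy-4-methylcyclohex-1-ene, via 6-O-isobutyryl epoxy alcohol 4 (not isolated)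
Conditions: i-PrCOCl (1.05 equiv), 2,4,6-collidine, CH2Cl2, −60 → −30 °C; then Ac2O, DMAP (cat.), 0 °C
Reagents that add atoms: isobutyryl chloride CC(C)C(=O)Cl; acetic anhydride CC(=O)OC(C)=O
Why: Sequential regioselective O-acylation in one pot, in which the C6 hydroxyl next to sp2 C1 reacts first with the bulky acid chloride and the C5 hydroxyl next to the fully substituted oxirane carbon is then acetylated, with no stereocentre touched (a cis-epoxy alcohol cannot undergo Payne rearrangement).

**Step 4**
Reactants: 5 5β-acetoxy-3β,4β-epoxy-6β-isobutyryloxy-4-methylcyclohex-1-ene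
Product: 6 5β-acetoxy-6β-isobutyryloxy-4α-methylcyclohex-1-ene-3α,4β-diol
Conditions: HClO4 (cat.), THF/H2O 3:1, 0 °C
Reagents that add atoms: water O
Why: Acid-catalysed anti hydrolysis of a vinyl oxirane, in which water attacks the allylic C3 with inversion (C4 is tertiary, neopentyl-like and deactivated by the neighbouring acetoxy group), which sets the α C3–O bond and frees the tertiary β hydroxyl at C4.

**Step 5**
Reactants: 6 5β-acetoxy-6β-isobutyryloxy-4α-methylcyclohex-1-ene-3α,4β-diol
Product: 7 5β-acetoxy-1α,2α-epoxy-6β-isobutyryloxy-4α-methylcyclohexane-3α,4β-diol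
Conditions: t-BuOOH (1.2 equiv), VO(acac)2 (3 mol%), CH2Cl2, 0 °C → rt
Reagents that add atoms: tert-butyl hydroperoxide CC(C)(C)OO
Why: Hydroxyl-directed vanadium-catalysed epoxidation in which the allylic C3 hydroxyl delivers oxygen to its own α face of the C1=C2 bond, which sets the α C2–O bond, while the allylic ester at C6 cannot direct.

**Step 6**
Reactants: 7 5β-acetoxy-1α,2α-epoxy-6β-isobutyryloxy-4α-methylcyclohexane-3α,4β-diol
Product: 8 5β-acetoxy-1α,2α-epoxy-3α,6β-bis(isobutyryloxy)-4α-methylcyclohexan-4β-ol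
Conditions: i-PrCOCl (1.5 equiv), pyridine, DMAP (cat.), CH2Cl2, 0 °C
Reagents that add atoms: isobutyryl chloride CC(C)C(=O)Cl
Why: DMAP-catalysed esterification of the only secondary hydroxyl (C3), with the tertiary C4 hydroxyl and the oxirane inert at 0 °C and no stereocentre changed.

**Step 7**
Reactants: 9 3-hydroxy-3-methylbutan-2-one; 10 2-bromoprop-2-enal (2-bromoacrolein)
Product: 14 (5S)-6-bromo-5-hydroxy-2-methyl-2-(trimethylsilyloxy)hept-6-en-3-one, via silyl ether 11 (not isolated), via enol borinate 12 (not isolated), via boron aldolate 13 (not isolated)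
Conditions: Me3SiCl (1.1 equiv), Et3N, DMAP (cat.), Et2O, 0 °C → rt; Ipc2BCl (1.4 equiv, enantiomer giving (S)-14), Et3N, 0 °C; 10 (1.5 equiv), −78 → −20 °C; H2O2, pH 7 buffer, MeOH, 0 °C
Reagents that add atoms: chlorotrimethylsilane C[Si](C)(C)Cl
Why: Paterson boron aldol reaction in which, after in-situ silylation of the tertiary hydroxyl, the methyl-ketone enol diisopinocampheylborinate from the chosen reagent enantiomer adds to the Si face of the non-enolisable aldehyde through a cyclic transition state, which sets C8 as S (about 80–90% ee, the minor enantiomer leaving as a separable diastereomer after step 8).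

**Step 8**
Reactants: 8 5β-acetoxy-1α,2α-epoxy-3α,6β-bis(isobutyryloxy)-4α-methylcyclohexan-4β-ol; 14 (5S)-6-bromo-5-hydroxy-2-methyl-2-(trimethylsilyloxy)hept-6-en-3-one (1.5 equiv)
Product: 16 (1S,2S,3S,4R,5S,6S)-5-acetoxy-2,4-dihydroxy-1-[(3S)-3-hydroxy-6-methyl-5-oxo-6-(trimethylsilyloxy)hept-1-en-2-yl]-4-methylcyclohexane-3,6-diyl bis(2-methylpropanoate), via iodohydrin 15 (not isolated)
Conditions: NiCl2(dme) (10 mol%), 4,4'-di-tert-butyl-2,2'-bipyridine (10 mol%), NaI (1 equiv), Et3N·HCl (1.5 equiv), Mn powder (3 equiv), DMPU, 25 °C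
Reagents that add atoms: none
Why: Nickel-catalysed reductive cross-electrophile coupling of an epoxide with an alkenyl bromide (Weix type, iodide co-catalysis), in which iodide opens the oxirane trans-diaxially at C1 (attack at C2 would be syn-axial to the C4 hydroxyl and the C6 ester), nickel abstracts the iodine to give the secondary C1 radical, and the alkenylnickel species captures this radical on the β face, equatorial, trans to O2 and away from the axial C3 ester, so that reductive elimination forms the C1–C7 bond with C1 as S and leaves O2 as the free hydroxyl.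

**Step 9**
Reactants: 16 (the coupled β-hydroxy ketone)
Product: 18 CNP0348997.1, (1S,2S,3S,4R,5S,6S)-5-acetoxy-1-[(3S,5S)-5,6-dihydroxy-6-methyl-3-(2-methylpropanoyloxy)hept-1-en-2-yl]-2,4-dihydroxy-4-methylcyclohexane-3,6-diyl bis(2-methylpropanoate), via silyl ether 17 (not isolated)
Conditions: SmI2 (30 mol%), i-PrCHO (6 equiv), THF, −10 °C; then 0.5 M aq. citric acid, THF, 0 °C → rt
Reagents that add atoms: isobutyraldehyde CC(C)C=O
Why: Evans–Tishchenko reduction in which, within the samarium-bound hemiacetal of the C8 hydroxyl and isobutyraldehyde, hydride shifts to the C10 ketone through a chair-like six-membered transition state, which gives the 1,3-anti diol monoester (C10 S) with the isobutyrate on O8 only, and the acidic work-up removes the trimethylsilyl group.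

**Compound list**
1 | toluene | Cc1ccccc1 | starting material
2 | (1S,2R)-3-methylcyclohexa-3,5-diene-1,2-diol | C1=CC=C(C)[C@@H](O)[C@H]1O | intermediate
3 | (1S,2S,3S,6R)-1-methyl-7-oxabicyclo[4.1.0]hept-4-ene-2,3-diol (oxirane cis to both hydroxyls) | C1=C[C@H]2O[C@@]2(C)[C@@H](O)[C@H]1O | intermediate
4 | 6-O-isobutyrate of 3 (ester on the hydroxyl next to the alkene) | C1=C[C@H]2O[C@@]2(C)[C@@H](O)[C@H]1OC(=O)C(C)C | intermediate (not isolated)
5 | 5β-acetoxy-3β,4β-epoxy-6β-isobutyryloxy-4-methylcyclohex-1-ene | C1=C[C@H]2O[C@@]2(C)[C@@H](OC(C)=O)[C@H]1OC(=O)C(C)C | intermediate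
6 | 5β-acetoxy-6β-isobutyryloxy-4α-methylcyclohex-1-ene-3α,4β-diol | C1=C[C@H](O)[C@@](C)(O)[C@@H](OC(C)=O)[C@H]1OC(=O)C(C)C | intermediate
7 | 5β-acetoxy-1α,2α-epoxy-6β-isobutyryloxy-4α-methylcyclohexane-3α,4β-diol | O1[C@@H]2[C@H]1[C@H](O)[C@@](C)(O)[C@@H](OC(C)=O)[C@H]2OC(=O)C(C)C | intermediate
8 | 5β-acetoxy-1α,2α-epoxy-3α,6β-bis(isobutyryloxy)-4α-methylcyclohexan-4β-ol | O1[C@@H]2[C@H]1[C@H](OC(=O)C(C)C)[C@@](C)(O)[C@@H](OC(C)=O)[C@H]2OC(=O)C(C)C | intermediate
9 | 3-hydroxy-3-methylbutan-2-one | CC(=O)C(C)(C)O | starting material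
10 | 2-bromoprop-2-enal | C=C(Br)C=O | starting material
11 | 3-methyl-3-(trimethylsilyloxy)butan-2-one | CC(=O)C(C)(C)O[Si](C)(C)C | intermediate (not isolated)
12 | enol diisopinocampheylborinate of 11 (hand of the Ipc groups not drawn here or in 13) | C=C(OB(C1CC2CC(C1C)C2(C)C)C1CC2CC(C1C)C2(C)C)C(C)(C)O[Si](C)(C)C | intermediate (not isolated)
13 | O-diisopinocampheylboryl (S)-aldolate | C=C(Br)[C@@H](OB(C1CC2CC(C1C)C2(C)C)C1CC2CC(C1C)C2(C)C)CC(=O)C(C)(C)O[Si](C)(C)C | intermediate (not isolated)
14 | (5S)-6-bromo-5-hydroxy-2-methyl-2-(trimethylsilyloxy)hept-6-en-3-one | C=C(Br)[C@@H](O)CC(=O)C(C)(C)O[Si](C)(C)C | intermediate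
15 | 5β-acetoxy-1β-iodo-3α,6β-bis(isobutyryloxy)-4α-methylcyclohexane-2α,4β-diol | I[C@H]1[C@H](O)[C@H](OC(=O)C(C)C)[C@@](C)(O)[C@@H](OC(C)=O)[C@H]1OC(=O)C(C)C | intermediate (not isolated)
16 | coupled β-hydroxy ketone (name in step 8) | C=C([C@H]1[C@H](O)[C@H](OC(=O)C(C)C)[C@@](C)(O)[C@@H](OC(C)=O)[C@H]1OC(=O)C(C)C)[C@@H](O)CC(=O)C(C)(C)O[Si](C)(C)C | intermediate
17 | 11-O-trimethylsilyl ether of the target | C=C([C@H]1[C@H](O)[C@H](OC(=O)C(C)C)[C@@](C)(O)[C@@H](OC(C)=O)[C@H]1OC(=O)C(C)C)[C@H](C[C@H](O)C(C)(C)O[Si](C)(C)C)OC(=O)C(C)C | intermediate (not isolated)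
18 | CNP0348997.1 (ring 1S,2S,3S,4R,5S,6S; side chain 8S,10S) | C=C([C@H]1[C@H](O)[C@H](OC(=O)C(C)C)[C@@](C)(O)[C@@H](OC(C)=O)[C@H]1OC(=O)C(C)C)[C@H](C[C@H](O)C(C)(C)O)OC(=O)C(C)C | target

**Totals**
Total steps: 9. Longest linear sequence: 8 (steps 1–6, 8, 9).

**Steps most likely to fail**

Step 8 is the weakest point. The in-situ iodide opening may go to C2 instead of C1, or the trans C6 ester may open the oxirane by participation. The iodohydrin may lose HOI to give the cyclohexene, and the hindered secondary radical may couple slowly or on the wrong face. The fallback sets out from 7 and comes back at 16. Epoxy alcohol 7 is opened with I2 and Ti(OiPr)4 in CH2Cl2 at 0 °C, where chelation by the C3 hydroxyl steers iodide to the distal carbon C1, to give the 1β-iodo-2α,3α,4β-triol F1. Its cis-2,3-diol is closed with trimethyl orthoisobutyrate and camphorsulfonic acid to the cyclic 2,3-orthoisobutyrate F2. Hydrolysis with aqueous acetic acid leaves the ester on the axial O3 and the hydroxyl on the equatorial O2, which is iodohydrin 15, now isolated with secured regiochemistry. 15 is then joined to 14 by metallaphotoredox cross-electrophile coupling (Ir[dF(CF3)ppy]2(dtbbpy)PF6, NiCl2(dme), 4,4'-di-tert-butyl-2,2'-bipyridine, (Me3Si)3SiH, Na2CO3, DME, blue light). Here a silyl radical abstracts the iodine, and no metal reductant or acid is present, to give 16.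

Step 4 may give attack of water at the tertiary C4 or at C1 (allylic transposition) through cationic character. The fallback sets out from 5 and comes back at 6. The vinyl oxirane is opened under buffered SN2 conditions with ClCH2CO2Cs and ClCH2CO2H in DMF at 40 °C, where a carboxylate cannot attack the tertiary carbon, to give the 3α-O-chloroacetate F3. The chloroacetyl group alone is then removed with thiourea and NaHCO3 in ethanol to give 6.

Step 2 has two alkenes that each carry a directing allylic hydroxyl, and both the diene diol and the vinyl oxirane are acid-sensitive, so the wrong alkene or over-oxidation is possible. The fallback sets out from 2 and comes back at 5. The less hindered distal hydroxyl of 2 is acylated first (i-PrCOCl, 2,4,6-collidine, CH2Cl2, −60 °C) to give (1S,6R)-6-hydroxy-5-methylcyclohexa-2,4-dien-1-yl 2-methylpropanoate F4, so that only the C5 hydroxyl can direct. Henbest epoxidation with mCPBA and NaHCO3 then gives 4, which is acetylated as in the second half of step 3 to 5; this also removes the selectivity demand of step 3.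

**Further compounds**
F1 | step 8 | 5β-acetoxy-1β-iodo-6β-isobutyryloxy-4α-methylcyclohexane-2α,3α,4β-triol | I[C@H]1[C@H](O)[C@H](O)[C@@](C)(O)[C@@H](OC(C)=O)[C@H]1OC(=O)C(C)C
F2 | step 8 | 2α,3α-O-(1-methoxy-2-methylpropylidene) orthoester of F1 | I[C@H]1[C@@H]2OC(OC)(C(C)C)O[C@@H]2[C@@](C)(O)[C@@H](OC(C)=O)[C@H]1OC(=O)C(C)C
F3 | step 4 | 5β-acetoxy-3α-chloroacetoxy-6β-isobutyryloxy-4α-methylcyclohex-1-en-4β-ol | C1=C[C@H](OC(=O)CCl)[C@@](C)(O)[C@@H](OC(C)=O)[C@H]1OC(=O)C(C)C
F4 | step 2 | (1S,6R)-6-hydroxy-5-methylcyclohexa-2,4-dien-1-yl 2-methylpropanoate | C1=CC=C(C)[C@@H](O)[C@H]1OC(=O)C(C)C
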